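## The problem

Target 17, (3R)-6,8-dihydroxy-3-[(10S)-10-methoxyundecyl]isochroman-1-one, is a 3,4-dihydroisocoumarin. A resorcinol ring A is fused through C4a–C8a to a δ-lactone ring B, whose only substituent is an eleven-carbon chain at C3 carrying a methyl ether at C10'. The two stereocentres, C3 (R) and C10' (S), lie nine methylene groups apart, so neither can steer the other and each must be set on its own in absolute terms. Any leakage at one centre gives a remote diastereomer that will hardly separate, so both must be set with high enantiomeric purity. The free resorcinol is acidic and easily oxidised, the lactone opens in base, and the C10' methyl ether rules out phenol methyl ethers, because a Lewis acid strong enough to cleave them would also attack C10'–OMe. A plan that never protects the phenols is therefore attractive. C3 is a carbinol carbon and stays safe as long as no step draws C3 or C4 into an enolisable or ionisable system. The enabling feature is that C6 with its oxygen, C5, C4a, C4, C3 and O2 are exactly the carbonyl carbon, α-carbon, β-carbon, C5, C6 and ring oxygen of a 6-substituted 5,6-dihydropyran-2-one. The remaining atoms C7, C8 with its oxygen, C8a and C1 are the four-carbon chain of an acetoacetate, so the oxygen pattern of ring A is that of a Michael–Claisen adduct once ring A is viewed at the cyclohexane-1,3-dione level.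

## Retrosynthesis

**17 ⇒ 16.** Ring A is first taken back to the cyclohexane-1,3-dione level. Adding two hydrogens across C4a–C5 gives the bicyclic enol lactone 16, (3R)-8-hydroxy-3-[(10S)-10-methoxyundecyl]-3,4,4a,5-tetrahydro-1H-isochromene-1,6(7H)-dione. No skeletal bond is cut. The gain is that C6 and C8 become carbonyl carbons and C7 and C8a become enolate positions, so the ring can be built by carbonyl condensation. A direct arene cut (C4–C4a or C1–C8a) would instead require a pre-made, protected resorcinol. The forward step is the dehydrogenation of a dihydroresorcylate; it must spare the lactone and the ether, and it removes the C4a centre, which therefore never needs control.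

**16 ⇒ 12 + 13.** Three bonds are cut together: C8a–C4a (Michael), C7–C6 (Claisen) and O2–C1 (ester exchange). This returns (6R)-6-[(10S)-10-methoxyundecyl]-5,6-dihydro-2H-pyran-2-one 12 and methyl acetoacetate 13. The lactone is preferred over an open-chain 5-hydroxyalk-2-enoate because it keeps the C3 oxygen tied up as an acyl oxygen until it is needed as a nucleophile, so no hydroxyl protection is required. The precursor is monocyclic, has one ring stereocentre and no arene. The forward reaction must achieve conjugate addition ahead of base-induced opening of 12, attack of a methyl-ketone enolate on a lactone carbonyl, and closure of the new lactone on the methyl ester.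

**12 ⇒ 11 ⇒ 9 + 10.** The C3=C4 double bond of the pyranone is cut by ring-closing metathesis, giving the acrylate 11. Its acyl C–O bond is then cut to the homoallylic alcohol 9, (4R,14S)-14-methoxypentadec-1-en-4-ol, and acryloyl chloride 10. Against a Z-selective olefination–lactonisation sequence, this route needs no protecting group and gets the Z-geometry from the ring. The precursor 9 is acyclic. The forward steps are an acylation and a metathesis of a well-behaved substrate class, which only needs dilution.

**9 ⇒ 7.** The allyl–carbinol bond (C3–C4 of 9) is cut to (11S)-11-methoxydodecanal 7. This is where the future C3 centre is set. The C14 centre is eleven atoms away, so only reagent control is possible, and an allylborane with a closed transition state is the most dependable choice for an unbranched aldehyde. The forward reaction must deliver the (4R) carbinol with high selectivity.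

**7 ⇒ 5 ⇒ 4 ⇒ 1 + 2.** The aldehyde is traced to the terminal alkene 5, (12S)-12-methoxytridec-1-ene, by ozonolysis (one carbon lost), and 5 to the alcohol 4, (2S)-tridec-12-en-2-ol, by O-methylation. Cutting C3–C4 of 4 gives the Grignard reagent 3 from 10-bromodec-1-ene 1 and (S)-propylene oxide 2. The C10' centre thus comes from the chiral pool, with no bond to it ever broken. The terminal alkene serves as a masked aldehyde that survives the Grignard and methylation steps.

## Roads not taken

**Alternative 1:** Hidden symmetry of the chain.
- **Cut:** the stretch C4–C3–C1'…C9'–C10'–C11' becomes C2-symmetric when both ends are written as chloromethyl carbinols, so C1'–C2' and C8'–C9' are cut together.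
- **Forward key step:** heptane-1,7-diylbis(magnesium bromide) A1 opens two molecules of (R)-epichlorohydrin A2 at the epoxide CH2 under CuI catalysis and gives (2R,12R)-1,13-dichlorotridecane-2,12-diol A3. A3 already holds both carbinol centres. The same spatial arrangement is called R at C3 and S at C10' in 17 only because one CH2Cl ends as C4 and the other as the methyl C11'.
- **Merits:** both stereocentres come from one inexpensive chiral-pool reagent in a single step, with no asymmetric reagent. Enantiomeric purity is upgraded statistically, because a wrong-handed unit ends mostly in the meso isomer.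
- **Weak points:** the two ends of A3 are identical and must be told apart by a statistical mono-functionalisation. A bis-Grignard reagent is prone to partial quenching. Ring A is not addressed at all: a protected resorcylic nucleophile must still be joined at C4, lactonised and deprotected, and the protecting groups cannot be methyl.
- **Comparison:** in stereocontrol this road is better than the chosen plan, whose C3 centre rests on one reagent-controlled allylation with an inseparable remote epimer as the penalty for leakage. The chosen plan sets against this a linear sequence without statistical steps or protecting groups, and a key step that makes ring A and the lactone together.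

**Alternative 2:** Alder–Rickert benzannulation.
- **Cut:** C8–C8a and C5–C4a, with ring A assembled around an acetylenic ester.
- **Forward key step:** 1,3-bis(trimethylsilyloxy)cyclohexa-1,3-diene A4 and methyl (5R,15S)-5-[(tert-butyldimethylsilyl)oxy]-15-methoxyhexadec-2-ynoate A5 undergo a Diels–Alder addition. The bicyclo[2.2.2]octadiene then expels its two-carbon bridge by retro-Diels–Alder reaction and gives methyl 2-[(2R,12S)-2-[(tert-butyldimethylsilyl)oxy]-12-methoxytridecyl]-4,6-bis(trimethylsilyloxy)benzoate A6.
- **Merits:** ring A arrives directly at the aromatic level with the correct substitution, since the nucleophilic diene terminus pairs with the β-carbon of the ynoate. The reaction type is established for resorcylates, and C3 is a silyl ether throughout and cannot epimerise.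
- **Weak points:** a β-alkyl ynoate is a sluggish dienophile, so temperatures well above 150 °C are to be expected, at which A4 also desilylates or decomposes. A5 needs the same kind of chiral carbinol as 9 plus an alkynoate homologation and a silylation, and A6 still needs desilylation and lactonisation.
- **Comparison:** the key step of this road is better precedented than step 7 and needs no separate aromatisation, which is a real advantage. The step count from alkene 5 is about the same. The chosen plan sets against it mild base-mediated conditions and the absence of any protecting group.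

**Alternative 3:** Directed C–H alkylation.
- **Cut:** C4–C4a and O2–C1, so that the whole lactone ring is closed onto an intact, protected resorcylic acid.
- **Forward key step:** 2,4-bis(benzyloxy)benzoic acid A7 and (2R)-2-[(10S)-10-methoxyundecyl]oxirane A8 react under Pd(OAc)2 catalysis (divalent palladium). The carboxylate directs palladation of the only free ortho C–H bond, the aryl–palladium bond opens the epoxide at its CH2 carbon, and the alkoxide lactonises to (3R)-6,8-bis(benzyloxy)-3-[(10S)-10-methoxyundecyl]isochroman-1-one A9.
- **Merits:** this is the most convergent road. The regiochemistry is unambiguous because the other ortho position is blocked, and the epoxide centre is carried over unchanged. From alkene 5 only four operations are needed (epoxidation, kinetic resolution, coupling, hydrogenolysis) against six in the chosen plan.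
- **Weak points:** enantiopure A8 from a terminal alkene in practice means a hydrolytic kinetic resolution that discards at least half of the chain. Such C–H alkylations normally run with the epoxide in excess, whereas A8 is the valuable partner here. An ortho-alkoxy group twists the carboxylate out of plane, and electron-rich salicylate-type acids are prone to protodecarboxylation under palladium catalysis. Two benzyl groups must be put on and removed.
- **Comparison:** this road is shorter and its key step has closer precedent than step 7; that must be conceded. The chosen plan sets against it full use of the chain material, no protecting groups, ring A from a commodity four-carbon ester, and independence from a C–H activation on a doubly alkoxylated acid whose behaviour is not assured.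

Key step: step 7

Remark on the chemistry: 16 is written as its C8 enol. The triketo form and the C6 enol are tautomers of the same compound, and both C4a epimers are carried on because step 8 removes that centre. Locants C1–C8a refer to the isochromanone skeleton of 17, and primed locants to its side chain.

## Route

Step 1
Reactants: 1 10-bromodec-1-ene; 2 (S)-2-methyloxirane [(S)-propylene oxide]
Product: 4 (2S)-tridec-12-en-2-ol, via dec-9-en-1-ylmagnesium bromide 3 (not isolated)
Conditions: Mg, THF, rt to 45 °C; then CuI (10 mol%), 2, THF, −30 to 0 °C; aq. NH4Cl
Reagents that add atoms: none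
Why: Copper-catalysed Grignard opening of a terminal epoxide at its CH2 carbon (SN2); no bond to the stereocentre of 2 is broken, so 4 keeps the (S) configuration of the chiral-pool epoxide.

Step 2
Reactants: 4 (2S)-tridec-12-en-2-ol
Product: 5 (12S)-12-methoxytridec-1-ene
Conditions: NaH, MeI, THF, 0 °C to rt
Reagents that add atoms: iodomethane, CI
Why: Williamson ether synthesis on the secondary alkoxide; the C–O bond at the stereocentre stays intact, so the configuration is retained.

Step 3
Reactants: 5 (12S)-12-methoxytridec-1-ene
Product: 7 (11S)-11-methoxydodecanal, via ozonide 6 (not isolated)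
Conditions: O3, CH2Cl2, −78 °C; then PPh3, −78 °C to rt
Reagents that add atoms: ozone, [O-][O+]=O
Why: Ozonolysis of a terminal alkene with reductive work-up; the secondary methyl ether is inert at −78 °C when the ozone stream is stopped at the end point, and the aldehyde has no α-stereocentre to lose.

Step 4
Reactants: 7 (11S)-11-methoxydodecanal
Product: 9 (4R,14S)-14-methoxypentadec-1-en-4-ol, via O-borinate 8 (not isolated)
Conditions: (−)-Ipc2B(allyl) (reagent from (+)-α-pinene, salt-free solution in pentane), Et2O, −78 °C; then 3 M NaOH, 30% H2O2, 0 °C to rt
Reagents that add atoms: (−)-B-allyldiisopinocampheylborane, C=CCB([C@H]1[C@H](C)[C@H]2C[C@@H](C1)C2(C)C)[C@H]1[C@H](C)[C@H]2C[C@@H](C1)C2(C)C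
Why: Brown allylboration through a closed chair transition state; the reagent derived from (+)-α-pinene delivers allyl to the Si face of unbranched aliphatic aldehydes, which gives the (4R) carbinol under pure reagent control, the C14 centre being too remote to interfere.

Step 5
Reactants: 9 (4R,14S)-14-methoxypentadec-1-en-4-ol; 10 acryloyl chloride
Product: 11 (4R,14S)-14-methoxypentadec-1-en-4-yl prop-2-enoate
Conditions: Et3N, DMAP (cat.), CH2Cl2, 0 °C
Reagents that add atoms: none
Why: O-acylation of a secondary alcohol by an acid chloride under nucleophilic catalysis; the carbinol C–O bond is untouched and low temperature prevents conjugate addition of the amine to the acrylate.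

Step 6
Reactants: 11 (4R,14S)-14-methoxypentadec-1-en-4-yl prop-2-enoate
Product: 12 (6R)-6-[(10S)-10-methoxyundecyl]-5,6-dihydro-2H-pyran-2-one
Conditions: second-generation Grubbs catalyst (H2IMes)(PCy3)Cl2Ru=CHPh (3 mol%), CH2Cl2 (0.005 M), 40 °C
Reagents that add atoms: none
Why: Ring-closing metathesis of the acrylate of a homoallylic alcohol, a standard entry to 6-substituted 5,6-dihydropyran-2-ones; loss of ethene drives it, the ring enforces the Z-alkene, and initiation at the unhindered terminal alkene followed by closure on the acrylate avoids acrylate dimerisation at high dilution.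

Step 7
Reactants: 12 (6R)-6-[(10S)-10-methoxyundecyl]-5,6-dihydro-2H-pyran-2-one; 13 methyl acetoacetate
Product: 16 (3R)-8-hydroxy-3-[(10S)-10-methoxyundecyl]-3,4,4a,5-tetrahydro-1H-isochromene-1,6(7H)-dione (8-enol form; both C4a epimers), via Michael adduct lactone 14 (not isolated), via hydroxy dione ester 15 (not isolated)
Conditions: 13 (1.5 equiv), NaOMe (0.2 equiv), MeOH, 0 °C to rt; then NaOMe (2.2 equiv), reflux; then solvent switched to THF by distillation, 60 °C; cold 1 M HCl to pH 3
Reagents that add atoms: none
Why: Proposed new method: the Michael–Claisen route from acetoacetates and open-chain alk-2-enoates to dihydroresorcylates is the closest known reaction type, and the extension proposed here is to let an α,β-unsaturated δ-lactone act as the enoate so that its ring oxygen is handed on to the acetoacetate ester; every elementary step is the lactone counterpart of a known ester reaction. With catalytic NaOMe the stabilised enolate of 13 adds to C4 of 12, anti to the C6 chain, and gives 14 (bond C8a–C4a). With excess NaOMe at reflux the methyl-ketone enolate of 14, present in small equilibrium share, attacks the lactone carbonyl in a 6-(enolendo)-exo-trig acyl substitution through a 2-oxabicyclo[3.3.1]nonane tetrahedral intermediate (the bridged geometry known from aldol closure of cyclohexenone–acetoacetate adducts); its collapse expels the C3 alkoxide, closes carbocycle A (bond C7–C6) and is pulled forward by deprotonation of the 1,3-dione 15. Should methoxide open the saturated lactone of 14 first, the methyl ester so formed undergoes the classical Dieckmann-type closure to the same 15, so both paths converge. The C3 alkoxide then closes ring B on the methyl ester by 6-exo-trig transesterification (bond O2–C1); exchanging MeOH for THF shifts this equilibrium to the lactone while the dione is still masked as its enolate and cannot form an enol ether with the free hydroxyl. The two new centres need no control: C4a is set anti to the chain by the substrate but is removed in step 8, C8a is enolised, and C3 keeps its configuration because no acidic hydrogen or leaving-group pathway touches it after the Michael step. The selectivity the step needs is conjugate addition ahead of γ-deprotonation and eliminative opening of 12 to a dienoate; it is secured by keeping the base catalytic in the first phase, where it is stored almost entirely as the weakly basic enolate of 13, and by using 13 in excess, which also suppresses double addition.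

Step 8
Reactants: 16 (3R)-8-hydroxy-3-[(10S)-10-methoxyundecyl]-3,4,4a,5-tetrahydro-1H-isochromene-1,6(7H)-dione
Product: 17 (3R)-6,8-dihydroxy-3-[(10S)-10-methoxyundecyl]isochroman-1-one
Conditions: Hg(OAc)2 (2.2 equiv), NaOAc, AcOH, reflux
Reagents that add atoms: none
Why: Dehydrogenation of a dihydroresorcylate to the resorcylate by divalent mercury (α-mercuration of the enol, then loss of mercury together with the C4a hydrogen), driven by aromatisation; the buffered acetic acid leaves the lactone, the methyl ether and the non-enolisable C3 centre untouched, and both C4a epimers converge on 17.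

## Compound list

1 | 10-bromodec-1-ene | C=CCCCCCCCCBr | starting material
2 | (S)-2-methyloxirane [(S)-propylene oxide] | C[C@H]1CO1 | starting material
3 | dec-9-en-1-ylmagnesium bromide | C=CCCCCCCCC[Mg]Br | intermediate (not isolated)
4 | (2S)-tridec-12-en-2-ol | C[C@H](O)CCCCCCCCCC=C | intermediate
5 | (12S)-12-methoxytridec-1-ene | CO[C@@H](C)CCCCCCCCCC=C | intermediate
6 | 3-[(10S)-10-methoxyundecyl]-1,2,4-trioxolane (ozonide, both ring epimers) | CO[C@@H](C)CCCCCCCCCC1OCOO1 | intermediate (not isolated)
7 | (11S)-11-methoxydodecanal | CO[C@@H](C)CCCCCCCCCC=O | intermediate
8 | (4R,14S)-14-methoxypentadec-1-en-4-yl diisopinocampheylborinate (Ipc groups from (+)-α-pinene) | CO[C@@H](C)CCCCCCCCC[C@H](CC=C)OB([C@H]1[C@H](C)[C@H]2C[C@@H](C1)C2(C)C)[C@H]1[C@H](C)[C@H]2C[C@@H](C1)C2(C)C | intermediate (not isolated)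
9 | (4R,14S)-14-methoxypentadec-1-en-4-ol | CO[C@@H](C)CCCCCCCCC[C@@H](O)CC=C | intermediate
10 | acryloyl chloride (prop-2-enoyl chloride) | C=CC(=O)Cl | starting material
11 | (4R,14S)-14-methoxypentadec-1-en-4-yl prop-2-enoate | CO[C@@H](C)CCCCCCCCC[C@H](CC=C)OC(=O)C=C | intermediate
12 | (6R)-6-[(10S)-10-methoxyundecyl]-5,6-dihydro-2H-pyran-2-one | CO[C@@H](C)CCCCCCCCC[C@@H]1CC=CC(=O)O1 | intermediate
13 | methyl acetoacetate (methyl 3-oxobutanoate) | CC(=O)CC(=O)OC | starting material
14 | methyl 2-[(2R)-2-[(10S)-10-methoxyundecyl]-6-oxooxan-4-yl]-3-oxobutanoate (ring C4 and side-chain C2 unassigned) | CO[C@@H](C)CCCCCCCCC[C@@H]1CC(C(C(C)=O)C(=O)OC)CC(=O)O1 | intermediate (not isolated)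
15 | methyl 6-[(2R,12S)-2-hydroxy-12-methoxytridecyl]-2,4-dioxocyclohexane-1-carboxylate (ring centres unassigned; present as its sodium enolate) | CO[C@@H](C)CCCCCCCCC[C@@H](O)CC1CC(=O)CC(=O)C1C(=O)OC | intermediate (not isolated)
16 | (3R)-8-hydroxy-3-[(10S)-10-methoxyundecyl]-3,4,4a,5-tetrahydro-1H-isochromene-1,6(7H)-dione (8-enol form, both C4a epimers) | CO[C@@H](C)CCCCCCCCC[C@@H]1CC2CC(=O)CC(O)=C2C(=O)O1 | intermediate
17 | (3R)-6,8-dihydroxy-3-[(10S)-10-methoxyundecyl]isochroman-1-one | CO[C@@H](C)CCCCCCCCC[C@@H]1Cc2cc(O)cc(O)c2C(=O)O1 | target

## Step count and risks

Total step count: 8. Longest linear sequence: 8 steps, from 1 to 17; 2, 10 and 13 enter as single commercial reagents.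

**Step 7 (key step, proposed new method).**
- What may go wrong: eliminative opening of 12 (γ-deprotonation at C5, then expulsion of the carboxylate from C6) could compete with conjugate addition and erase the C3 centre. The methyl-ketone enolate may fail to reach the lactone carbonyl through the bridged transition state, so the sequence stalls at 14 or drifts into retro-Claisen deacetylation. Relactonisation may stay incomplete, leaving 15, whose free hydroxyl can form an enol ether with the dione on acidification.
- Fallback: it uses the open-chain acceptor for which the Michael–Claisen sequence is established; it sets out from 9 and comes back to the route at 17. Alcohol 9 would be silylated (TBSCl, imidazole, DMF) to tert-butyl{[(4R,14S)-14-methoxypentadec-1-en-4-yl]oxy}dimethylsilane F1. Cross-metathesis with methyl acrylate (second-generation Hoveyda–Grubbs catalyst (H2IMes)Cl2Ru=CH(C6H4-2-OiPr), CH2Cl2, 40 °C) would give methyl (2E,5R,15S)-5-[(tert-butyldimethylsilyl)oxy]-15-methoxyhexadec-2-enoate F2. With 13 and NaOMe in refluxing MeOH, F2 should pass through the Michael adduct dimethyl 2-acetyl-3-[(2R,12S)-2-[(tert-butyldimethylsilyl)oxy]-12-methoxytridecyl]pentanedioate F3 to methyl 6-[(2R,12S)-2-[(tert-butyldimethylsilyl)oxy]-12-methoxytridecyl]-2,4-dioxocyclohexane-1-carboxylate F4. Dehydrogenation as in step 8 would give methyl 2-[(2R,12S)-2-[(tert-butyldimethylsilyl)oxy]-12-methoxytridecyl]-4,6-dihydroxybenzoate F5. Desilylation with aqueous HF in MeCN, followed by lactonisation of the resulting o-(2-hydroxyalkyl)benzoate (TsOH cat., toluene, 60 °C), would deliver 17. The price is three more steps and one protecting group.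

**Step 8.**
- What may go wrong: dehydrogenation may be incomplete, or the electron-rich enol and the product resorcinol may be mercurated or over-oxidised; prolonged heating in acetic acid could also open the β-keto lactone.
- Fallback: a halogenation–elimination route in place of direct dehydrogenation; it sets out from 16 and comes back at 17. Bromine (3 equiv) in AcOH at rt to 60 °C should brominate the dione, aromatise it by loss of HBr and brominate the two free ring positions, giving (3R)-5,7-dibromo-6,8-dihydroxy-3-[(10S)-10-methoxyundecyl]isochroman-1-one F6. Hydrogenolysis of both C–Br bonds (H2, Pd/C, Et3N, EtOAc) would then give 17.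

**Step 4.**
- What may go wrong: facial selectivity may be insufficient (traces of magnesium salts, warming during addition). The (4S) epimer of 9 is a remote diastereomer that would travel unseparated to 17.
- Fallback: the carbinol centre is set by resolution and not by reagent control; it sets out from 5 and comes back at 9. Epoxidation of 5 (mCPBA, CH2Cl2) would give 2-[(10S)-10-methoxyundecyl]oxirane as both C2 epimers F7. Hydrolytic kinetic resolution with the (salen)Co(OAc) complex of trivalent cobalt, using the catalyst enantiomer that hydrolyses the (2S)-epoxide faster, would leave (2R)-2-[(10S)-10-methoxyundecyl]oxirane F8 beside the easily removed (2S,12S)-12-methoxytridecane-1,2-diol F9. Opening of F8 with vinylmagnesium bromide and CuI (cat.) at the CH2 carbon would give 9. Purity can be driven high at the cost of at least half of the material.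

**Step 6.**
- What may go wrong: intermolecular metathesis may lead to oligomers, or the catalyst may be sequestered by chelation of the acrylate carbonyl to ruthenium, so that conversion stops.
- Fallback: a Z-selective olefination followed by lactonisation; it sets out from 9 and comes back at 12. The silyl ether F1 described above would be ozonised (O3, CH2Cl2, −78 °C; PPh3) to (3R,13S)-3-[(tert-butyldimethylsilyl)oxy]-13-methoxytetradecanal F10. Still–Gennari olefination with methyl bis(2,2,2-trifluoroethyl)phosphonoacetate (KN(SiMe3)2, 18-crown-6, THF, −78 °C) would give methyl (2Z,5R,15S)-5-[(tert-butyldimethylsilyl)oxy]-15-methoxyhexadec-2-enoate F11. Aqueous HF in MeCN would remove the silyl group and the Z-hydroxy ester would lactonise to 12.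

## Further compounds

F1 | step 7 | tert-butyl{[(4R,14S)-14-methoxypentadec-1-en-4-yl]oxy}dimethylsilane | CO[C@@H](C)CCCCCCCCC[C@H](CC=C)O[Si](C)(C)C(C)(C)C
F2 | step 7 | methyl (2E,5R,15S)-5-[(tert-butyldimethylsilyl)oxy]-15-methoxyhexadec-2-enoate | CO[C@@H](C)CCCCCCCCC[C@H](C/C=C/C(=O)OC)O[Si](C)(C)C(C)(C)C
F3 | step 7 | dimethyl 2-acetyl-3-[(2R,12S)-2-[(tert-butyldimethylsilyl)oxy]-12-methoxytridecyl]pentanedioate | CO[C@@H](C)CCCCCCCCC[C@H](CC(CC(=O)OC)C(C(C)=O)C(=O)OC)O[Si](C)(C)C(C)(C)C
F4 | step 7 | methyl 6-[(2R,12S)-2-[(tert-butyldimethylsilyl)oxy]-12-methoxytridecyl]-2,4-dioxocyclohexane-1-carboxylate | CO[C@@H](C)CCCCCCCCC[C@H](CC1CC(=O)CC(=O)C1C(=O)OC)O[Si](C)(C)C(C)(C)C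
F5 | step 7 | methyl 2-[(2R,12S)-2-[(tert-butyldimethylsilyl)oxy]-12-methoxytridecyl]-4,6-dihydroxybenzoate | CO[C@@H](C)CCCCCCCCC[C@H](Cc1cc(O)cc(O)c1C(=O)OC)O[Si](C)(C)C(C)(C)C
F6 | step 8 | (3R)-5,7-dibromo-6,8-dihydroxy-3-[(10S)-10-methoxyundecyl]isochroman-1-one | CO[C@@H](C)CCCCCCCCC[C@@H]1Cc2c(Br)c(O)c(Br)c(O)c2C(=O)O1
F7 | step 4 | 2-[(10S)-10-methoxyundecyl]oxirane (both C2 epimers) | CO[C@@H](C)CCCCCCCCCC1CO1
F8 | step 4 | (2R)-2-[(10S)-10-methoxyundecyl]oxirane | CO[C@@H](C)CCCCCCCCC[C@@H]1CO1
F9 | step 4 | (2S,12S)-12-methoxytridecane-1,2-diol | CO[C@@H](C)CCCCCCCCC[C@H](O)CO
F10 | step 6 | (3R,13S)-3-[(tert-butyldimethylsilyl)oxy]-13-methoxytetradecanal | CO[C@@H](C)CCCCCCCCC[C@H](CC=O)O[Si](C)(C)C(C)(C)C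
F11 | step 6 | methyl (2Z,5R,15S)-5-[(tert-butyldimethylsilyl)oxy]-15-methoxyhexadec-2-enoate | CO[C@@H](C)CCCCCCCCC[C@H](C/C=C\C(=O)OC)O[Si](C)(C)C(C)(C)C
A1 | alternative 1 | heptane-1,7-diylbis(magnesium bromide) | Br[Mg]CCCCCCC[Mg]Br
A2 | alternative 1 | (R)-epichlorohydrin | ClC[C@H]1CO1
A3 | alternative 1 | (2R,12R)-1,13-dichlorotridecane-2,12-diol | ClC[C@H](O)CCCCCCCCC[C@@H](O)CCl
A4 | alternative 2 | 1,3-bis(trimethylsilyloxy)cyclohexa-1,3-diene | C[Si](C)(C)OC1=CC(O[Si](C)(C)C)=CCC1
A5 | alternative 2 | methyl (5R,15S)-5-[(tert-butyldimethylsilyl)oxy]-15-methoxyhexadec-2-ynoate | CO[C@@H](C)CCCCCCCCC[C@H](CC#CC(=O)OC)O[Si](C)(C)C(C)(C)C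
A6 | alternative 2 | methyl 2-[(2R,12S)-2-[(tert-butyldimethylsilyl)oxy]-12-methoxytridecyl]-4,6-bis(trimethylsilyloxy)benzoate | CO[C@@H](C)CCCCCCCCC[C@H](Cc1cc(O[Si](C)(C)C)cc(O[Si](C)(C)C)c1C(=O)OC)O[Si](C)(C)C(C)(C)C
A7 | alternative 3 | 2,4-bis(benzyloxy)benzoic acid | OC(=O)c1ccc(OCc2ccccc2)cc1OCc1ccccc1
A8 | alternative 3 | (2R)-2-[(10S)-10-methoxyundecyl]oxirane | CO[C@@H](C)CCCCCCCCC[C@@H]1CO1
A9 | alternative 3 | (3R)-6,8-bis(benzyloxy)-3-[(10S)-10-methoxyundecyl]isochroman-1-one | CO[C@@H](C)CCCCCCCCC[C@@H]1Cc2cc(OCc3ccccc3)cc(OCc3ccccc3)c2C(=O)O1
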